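**Design of a total synthesis of CNP0303209.1 (22): ring A by Claisen refolding of a pyranone-masked triketo ester**

## The problem

The target 22 is an unsymmetrical diarylmethane. Ring A is a fully substituted acylphloroglucinol, numbered here C1' (2-methylbutanoyl), C2' (OH), C3' (Me), C4' (OMe), C5' (CH2 bridge) and C6' (OH). One methylene carbon ties it to C8 of 5,7-dihydroxy-2,2,6-trimethylchroman-4-one (ring B the arene, ring C the pyranone).

Both arenes are hexasubstituted, so every position must be placed, not found. On ring A the single methyl ether must be the oxygen para to the acyl group. On ring B the methyl must sit at C6, para to the pyranone oxygen, although closing ring C on the other ortho oxygen would give the 8-methyl isomer.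

The bridge joins two different phloroglucinol nuclei, and a plain formaldehyde condensation would give both symmetrical dimers beside the wanted one.

The only stereocentre is the (R) carbon alpha to the aryl ketone. Nothing else in the molecule can control it, so it has to be bought and then kept away from conditions that enolize that ketone or ionize an acyl donor.

The finished molecule is fragile. Acid or base cuts and exchanges the bridge through quinone methides, the acyl group can be lost, ring C can open and reclose, and the free phenols are air-sensitive in base. The joining step must therefore be late, mild and free of deprotection.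

What makes a short entry possible is that ring A has the alternating carbonyl pattern of a folded tetraketide with the 2-methylbutanoyl unit as starter. The C1'-C2' bond is a Claisen bond, and C3'-Me and C4'-OMe map onto C3 and the 4-oxygen of a 2-pyranone that masks the chain.

## Retrosynthesis

**Bridge (22 to 13 + 20).** The first cut is the C5'-CH2 bond. Cutting here, and not through a ring, leaves two arenes that each have exactly one unsubstituted carbon, so the joining step has no regiochemistry to decide. To suppress symmetrical dimers, the methylene carbon is placed on one partner beforehand as a Mannich base. Thus 22 goes back to the ring A ketone 13 and the 8-(dimethylaminomethyl)chromanone 20, which on warming loses dimethylamine to give the ortho-quinone methide 21. The bridge carbon is put on the chromanone because that half is achiral and cheaper, so the enantiopure 13 can be the limiting partner. The forward step must form the C-C bond near neutrality, so that bridge and stereocentre are not disturbed.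

**Mannich base (20 to 19).** The C8-CH2N bond is cut. Chromanone 19 has only C8 free, and C8 is ortho to the C7 hydroxyl that is later needed to expel the amine. The forward reaction is a simple aminomethylation.

**Ring C (19 to 18 to 16 + 17).** Ring C is cut at C4-C4a and O1-C2, the bonds made when a phenol is acylated and cyclized by 3,3-dimethylacrylic acid 17.

- From 2-methylphloroglucinol the acylated intermediate has two ortho hydroxyls and ring C can close on either. A mixture of 6-methyl and 8-methyl chromanones is then expected, and the two can interconvert by ring opening.
- The two hydroxyls that flank the methyl are therefore masked. Compound 19 goes back to the dimethyl ether 18, and 18 to 3,5-dimethoxy-4-methylphenol 16 plus 17.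
- Phenol 16 has one hydroxyl and two equivalent ortho carbons, so only one chromanone can form.
- The price is two extra steps, one to make 16 and one to demethylate. The forward demethylation must not open ring C.

**Phenol (16 to 14).** The C-O bond para to the methyl is cut. In 2,6-dimethoxytoluene 14 the carbon para to methyl is the only C-H without an ortho substituent, which is the position sterically controlled iridium borylation selects. Oxidation of boronate 15 gives 16. Electrophilic substitution would instead go ortho to a methoxy group.

**Ring A (13 to 11), the key cut.** The C1'-C2' bond is cut, with C2' taken back to an ester carbon.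

- The neighbouring cut, C1'-CO by Friedel-Crafts acylation, would need a selectively mono-methylated methylphloroglucinol. It would also expose the chiral acyl donor to a Lewis acid.
- The Claisen cut makes the benzene ring with all five substituents already placed.
- The ester is held as the lactone of 2-pyranone 11. The pyranone locks the C2'-C3' double bond cis, carries C4'-OMe as its 4-methoxy group and C3'-Me as its 3-methyl group, and is an isomer of 13.
- The forward step must open the lactone and close by C-acylation, not aldol, without touching the stereocentre. Methoxide opens the lactone to ester 12.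

**Side chain (11 to 5 + 8).** The bond between the side-chain CH2 and the ketone carbon is cut. This gives 4-methoxy-3,6-dimethyl-2-pyranone 5, whose vinylogous 6-methyl group is the only acidic site once C3 is methylated. The other piece is the Weinreb amide 8 of (R)-2-methylbutanoic acid 6. The amide is chosen over an ester or chloride because its adduct 10 does not collapse until quench, so the acidic product ketone never meets the carbanion 9.

**Pyranone (5 to 4 to 3 to 1).** The O-methyl bond is cut first, then the C3-methyl bond. Triacetic acid lactone 1 is alkylated at C3 with formaldehyde and thiophenol through the methylidene dione 2 to give sulfide 3. Direct C-methylation of 1 would compete with O-methylation. Desulfurization gives 4, and O-methylation gives 5.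

## Roads not taken

**Alternative 1:** Ring A by cyclobutenone benzannulation.

- The cut: ring A is taken apart into 3-ethoxy-2-methylcyclobut-2-en-1-one A2 and a methoxyalkyne A3, which is a benzyl-protected chromanone carrying a 3-methoxypropargyl group at C8.
- Forward key step: heating opens A2 to a vinylketene, which adds to the ynol ether. The resulting vinylcyclobutenone opens (4π) and recloses (6π) to give phenol A1. The C5'-C6' and C3'-C4' bonds form and the C1'-C6' bond is remade.
- Merits: five of the six ring A substituents are fixed in one thermal step with full regiocontrol. The bridge is already in A3, so no two phenols need to be cross-coupled. In this respect the route is better than the chosen plan.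
- Weak points:
  - A1 has no acyl group and an ethyl ether at C2'. The chiral acyl unit must then be introduced by Lewis-acid Friedel-Crafts acylation on a diarylmethane, which is exactly where the bridge and the stereocentre are most at risk.
  - The ethyl ether must be cleaved beside the methyl ether. Chelation to the new ketone makes this plausible.
  - Two benzyl ethers must still be removed.
  - A3 presupposes a 6-methyl chromanone functionalized at C8, so the ring B regiochemistry problem is not avoided, and ynol ethers are labile.
- Comparison: the chosen plan needs a separate Mannich device for the bridge. Against that, it delivers ring A with the acyl group in place and no protecting group, from inexpensive 1, and the stereocentre never meets a Lewis acid.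

**Alternative 2:** Both acyl groups by a double photo-Fries shift.

- The cut: both aryl-carbonyl bonds (C1'-CO and C4a-C4) are cut. The precursor is triester A5, a diarylmethane bearing two (R)-2-methylbutanoates on ring A and a 3-methylbut-2-enoate on ring B, with methoxymethyl ethers on the C5 and C7 oxygens.
- Forward key step: UV light homolyses the ArO-CO bonds and the caged acyl radicals recombine at C1' and C4a to give diketone A4. No ring closes.
- Merits: no Lewis acid is used. In A4 only the C8a oxygen is free to add to the enone, so the chromanone regiochemistry is settled by protection, without a symmetric-phenol detour and a demethylation. This is as good as or better than the chosen plan.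
- Weak points:
  - Two independent photochemical events must both succeed on one molecule.
  - Cage escape returns phenols, and the branched acyl radical can decarbonylate.
  - The unsaturated ester is itself a chromophore.
  - A second equivalent of the chiral acid is spent on an ester that must be hydrolysed.
  - A5 needs five differentiated oxygen substituents on an unsymmetrical diarylmethane whose bridge still has to be made selectively.
  - The final acid removal of the acetals endangers the bridge.
- Comparison: the chosen plan sets against this ground-state steps of predictable efficiency, single use of the chiral acid and a bridge made last.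

**Alternative 3:** Ring B by photo-Wolff benzannulation.

- The cut: ring B is taken apart into diazo ketone A7 and siloxyalkyne A8, which carries ring A as a trimethoxy(methyl)benzyl group.
- Forward key step: irradiation of A7 gives an ethoxy vinylketene by Wolff shift. It adds to A8, and 4π opening and 6π closure give phenol A6. The C5-C6, C6-C7, C8-C8a and C4a-C8a bonds form.
- Merits: ring B is regiodefined with three differentiated oxygens (free OH at C8a, silyl at C7, ethyl at C5), so ring C can close only one way. The bridge is carried in from the alkyne. On ring B regiochemistry this is the best of the four plans.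
- Weak points:
  - A6 lacks both acyl groups. Two Friedel-Crafts acylations must then discriminate between two electron-rich rings of an acid-labile diarylmethane.
  - Two of the three ring A methyl ethers must be cleaved while the third is kept.
  - The ethyl and silyl groups must be removed.
  - The stereocentre enters late under Lewis acid.
  - A7 and A8 each need several steps.
- Comparison: the chosen plan accepts a longer chromanone branch (steps 7 to 9). In return both halves arrive fully functionalized, and the last step forms only the bridge.

Key step: step 6

Assumption: (R)-2-methylbutanoic acid 6 is taken as a purchasable single enantiomer; the route never makes or corrects this centre, it only preserves it.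

## Route

Step 1
Reactants: 1 triacetic acid lactone (4-hydroxy-6-methyl-2H-pyran-2-one)
Product: 3 4-hydroxy-6-methyl-3-[(phenylsulfanyl)methyl]-2H-pyran-2-one, via 6-methyl-3-methylidenepyran-2,4-dione 2 (not isolated)
Conditions: (CH2O)n, PhSH, piperidine (cat.), AcOH (cat.), EtOH, 70 °C
Reagents that add atoms: formaldehyde (from paraformaldehyde), C=O; thiophenol, Sc1ccccc1
Why: Knoevenagel condensation at the nucleophilic C3 gives 2, which thiophenol should intercept by thia-Michael addition faster than a second molecule of 1 can add; this three-component C3-alkylation is established for 4-hydroxy-2-pyranones.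

Step 2
Reactants: 3 4-hydroxy-6-methyl-3-[(phenylsulfanyl)methyl]-2H-pyran-2-one
Product: 4 4-hydroxy-3,6-dimethyl-2H-pyran-2-one
Conditions: Raney Ni (acetone-deactivated), EtOH, reflux
Reagents that add atoms: none
Why: Reductive desulfurization (C-S hydrogenolysis) converts the sulfanylmethyl group into the C3 methyl group; deactivated Raney Ni should leave the pyranone double bonds untouched.

Step 3
Reactants: 4 4-hydroxy-3,6-dimethyl-2H-pyran-2-one
Product: 5 4-methoxy-3,6-dimethyl-2H-pyran-2-one
Conditions: Me2SO4, K2CO3, acetone, reflux
Reagents that add atoms: dimethyl sulfate, COS(=O)(=O)OC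
Why: O-alkylation of the vinylogous acid; 4-hydroxy-2-pyranones are methylated by dimethyl sulfate mainly at the 4-oxygen, and the minor 2-methoxy-4-pyranone isomer should be separable.

Step 4
Reactants: 6 (R)-2-methylbutanoic acid
Product: 8 (2R)-N-methoxy-N,2-dimethylbutanamide, via (2R)-1-(imidazol-1-yl)-2-methylbutan-1-one 7 (not isolated)
Conditions: CDI, CH2Cl2, 0 °C to rt; then MeNH(OMe)·HCl, rt
Reagents that add atoms: N,O-dimethylhydroxylamine hydrochloride, CNOC.Cl; 1,1'-carbonyldiimidazole, O=C(n1ccnc1)n1ccnc1 (its imidazole is held only in 7)
Why: Weinreb amide formation through the acyl imidazole; an alpha-alkyl acid has no oxazolone pathway and no strong base is present, so the (R) centre should be retained.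

Step 5
Reactants: 5 4-methoxy-3,6-dimethyl-2H-pyran-2-one; 8 (2R)-N-methoxy-N,2-dimethylbutanamide
Product: 11 4-methoxy-3-methyl-6-[(3R)-3-methyl-2-oxopentyl]-2H-pyran-2-one, via (4-methoxy-3-methyl-2-oxo-2H-pyran-6-yl)methyllithium 9 (not isolated), via lithium hemiaminal alkoxide 10 (not isolated)
Conditions: 5 (1.3 equiv), LiN(iPr)2 (1.25 equiv), THF, -78 °C; then 8, -78 to -40 °C; aq NH4Cl
Reagents that add atoms: lithium diisopropylamide, [Li]N(C(C)C)C(C)C (lithium is held only in 9 and 10)
Why: Deprotonation of the vinylogous 6-methyl group (C3 is blocked) gives 9, which is C-acylated by the Weinreb amide; the chelated adduct 10 persists until quench, so the acidic product ketone never meets the carbanion and over-addition is excluded. The delocalized anion 9 is a weak base and the amide alpha-proton is hindered, so the stereocentre should survive.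

Step 6
Reactants: 11 4-methoxy-3-methyl-6-[(3R)-3-methyl-2-oxopentyl]-2H-pyran-2-one
Product: 13 (2R)-1-(2,6-dihydroxy-4-methoxy-3-methylphenyl)-2-methylbutan-1-one, via methyl (2E,8R)-3-methoxy-2,8-dimethyl-5,7-dioxodec-2-enoate 12 (not isolated)
Conditions: Mg(OMe)2 (4 equiv), MeOH, reflux; then 1 M HCl, 0 °C
Reagents that add atoms: magnesium methoxide, CO[Mg]OC (its methoxide is held only in 12 and leaves again as methanol)
Why: Methoxide from Mg(OMe)2 adds to the lactone carbonyl of 11 and opens the ring to the magnesium enolate of 12, in which the former C3=C4 double bond holds the ester carbon and the diketone chain cis (E by the sequence rules). The methylene between the two ketones (future C1') then attacks the ester carbon (future C2') in a 6-(enolendo)-exo-trig Claisen closure, methoxide leaves and enolization gives the arene, so the step is overall an isomerization of 11. The closest known reaction type is the Mg(OMe)2 recyclization of 6-(2-oxoalkyl)-4-oxygenated 2-pyranones and of open 3,5,7-triketo esters to acylphloroglucinols. No stereocentre is formed; the existing (R) centre lies next to a ketone that is held first as the chelated diketone enolate and then as the phenoxide-conjugated aryl ketone, so its proton is never the acidic one. The selectivity needed is C-acylation over O-acylation and over aldol closure: O-acylation only returns 11 reversibly, and the aldol path would have to use the ester alpha-carbon, which is a fully substituted enol-ether carbon whose methyl group blocks aromatization. Magnesium chelation of the diketone and ester oxygens holds the chain folded for the Claisen mode, and the pyranone 4-methoxy and 3-methyl groups become C4'-OMe and C3'-Me without any aromatic substitution.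

Step 7
Reactants: 14 2,6-dimethoxytoluene
Product: 16 3,5-dimethoxy-4-methylphenol, via 2-(3,5-dimethoxy-4-methylphenyl)-4,4,5,5-tetramethyl-1,3,2-dioxaborolane 15 (not isolated)
Conditions: [Ir(OMe)(cod)]2 (cat.), 4,4'-di-tert-butyl-2,2'-bipyridine (cat.), B2pin2, THF, 80 °C; then aq KHSO5 (Oxone), acetone, rt
Reagents that add atoms: bis(pinacolato)diboron, CC1(C)OB(OC1(C)C)B1OC(C)(C)C(C)(C)O1 (boron is held only in 15); potassium peroxymonosulfate, OOS(=O)(=O)[O-].[K+]
Why: Iridium-catalysed C-H borylation is sterically controlled and the C-H para to the methyl group is the only one without an ortho substituent; one-pot oxidation of the C-B bond gives the phenol.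

Step 8
Reactants: 16 3,5-dimethoxy-4-methylphenol; 17 3,3-dimethylacrylic acid
Product: 18 5,7-dimethoxy-2,2,6-trimethylchroman-4-one
Conditions: P2O5/MeSO3H (Eaton's reagent), 70 °C
Reagents that add atoms: none
Why: Tandem Friedel-Crafts acylation ortho to the hydroxyl and oxa-Michael closure, the standard chromanone synthesis from electron-rich phenols; 16 has one hydroxyl and two equivalent ortho carbons, so a single chromanone with the methyl at C6 is expected. The methyl ethers are stable to this medium.

Step 9
Reactants: 18 5,7-dimethoxy-2,2,6-trimethylchroman-4-one
Product: 19 5,7-dihydroxy-2,2,6-trimethylchroman-4-one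
Conditions: BBr3 (4 equiv), CH2Cl2, -78 to 0 °C; then MeOH, H2O
Reagents that add atoms: none
Why: Lewis-acid cleavage of aryl methyl ethers; the C5 ether is activated by chelation to the ketone and the C7 ether is para to it. The low temperature is chosen so that ring C is not opened and reclosed on the other oxygen.

Step 10
Reactants: 19 5,7-dihydroxy-2,2,6-trimethylchroman-4-one
Product: 20 8-[(dimethylamino)methyl]-5,7-dihydroxy-2,2,6-trimethylchroman-4-one
Conditions: CH2(NMe2)2, 1,4-dioxane, 80 °C
Reagents that add atoms: bis(dimethylamino)methane, CN(C)CN(C)C
Why: Phenol Mannich aminomethylation with a preformed aminal; C8 is the only free ring position and is activated by three oxygens, and the neutral medium should avoid aminomethylation alpha to the ketone.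

Step 11
Reactants: 13 (2R)-1-(2,6-dihydroxy-4-methoxy-3-methylphenyl)-2-methylbutan-1-one; 20 8-[(dimethylamino)methyl]-5,7-dihydroxy-2,2,6-trimethylchroman-4-one
Product: 22 (2R)-1-{3-[(5,7-dihydroxy-2,2,6-trimethyl-4-oxochroman-8-yl)methyl]-2,6-dihydroxy-4-methoxy-5-methylphenyl}-2-methylbutan-1-one, via 5-hydroxy-2,2,6-trimethyl-8-methylidene-2,3-dihydrochromene-4,7-dione 21 (not isolated)
Conditions: 20 (1.2 equiv), 1,4-dioxane, 100 °C, N2 stream
Reagents that add atoms: none
Why: Thermal loss of dimethylamine from the ortho-hydroxybenzylamine gives ortho-quinone methide 21, and the only free carbon of 13 (C5') adds to it in a conjugate Friedel-Crafts alkylation followed by rearomatization, the known Mannich-base route to methylene-bridged phloroglucinols. Compound 20 has no free ring carbon and cannot oligomerize, and no strong acid or base is present to epimerize the ketone or scramble the bridge.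

## Compound list

1 | triacetic acid lactone (4-hydroxy-6-methyl-2H-pyran-2-one) | Cc1cc(O)cc(=O)o1 | starting material
2 | 6-methyl-3-methylidene-2H-pyran-2,4(3H)-dione | C=C1C(=O)C=C(C)OC1=O | intermediate
3 | 4-hydroxy-6-methyl-3-[(phenylsulfanyl)methyl]-2H-pyran-2-one | Cc1cc(O)c(CSc2ccccc2)c(=O)o1 | intermediate
4 | 4-hydroxy-3,6-dimethyl-2H-pyran-2-one | Cc1cc(O)c(C)c(=O)o1 | intermediate
5 | 4-methoxy-3,6-dimethyl-2H-pyran-2-one | COc1cc(C)oc(=O)c1C | intermediate
6 | (R)-2-methylbutanoic acid | CC[C@@H](C)C(O)=O | starting material
7 | (2R)-1-(1H-imidazol-1-yl)-2-methylbutan-1-one | CC[C@@H](C)C(=O)n1ccnc1 | intermediate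
8 | (2R)-N-methoxy-N,2-dimethylbutanamide | CC[C@@H](C)C(=O)N(C)OC | intermediate
9 | (4-methoxy-3-methyl-2-oxo-2H-pyran-6-yl)methyllithium | [Li]Cc1cc(OC)c(C)c(=O)o1 | intermediate
10 | lithium (3R)-2-[methoxy(methyl)amino]-1-(4-methoxy-3-methyl-2-oxo-2H-pyran-6-yl)-3-methylpentan-2-olate (C2 configuration undefined) | CC[C@@H](C)C(O[Li])(Cc1cc(OC)c(C)c(=O)o1)N(C)OC | intermediate
11 | 4-methoxy-3-methyl-6-[(3R)-3-methyl-2-oxopentyl]-2H-pyran-2-one | CC[C@@H](C)C(=O)Cc1cc(OC)c(C)c(=O)o1 | intermediate
12 | methyl (2E,8R)-3-methoxy-2,8-dimethyl-5,7-dioxodec-2-enoate | CC[C@@H](C)C(=O)CC(=O)C/C(OC)=C(C)\C(=O)OC | intermediate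
13 | (2R)-1-(2,6-dihydroxy-4-methoxy-3-methylphenyl)-2-methylbutan-1-one | CC[C@@H](C)C(=O)c1c(O)cc(OC)c(C)c1O | intermediate
14 | 2,6-dimethoxytoluene (1,3-dimethoxy-2-methylbenzene) | COc1cccc(OC)c1C | starting material
15 | 2-(3,5-dimethoxy-4-methylphenyl)-4,4,5,5-tetramethyl-1,3,2-dioxaborolane | COc1cc(B2OC(C)(C)C(C)(C)O2)cc(OC)c1C | intermediate
16 | 3,5-dimethoxy-4-methylphenol | COc1cc(O)cc(OC)c1C | intermediate
17 | 3,3-dimethylacrylic acid (3-methylbut-2-enoic acid) | CC(C)=CC(O)=O | starting material
18 | 5,7-dimethoxy-2,2,6-trimethylchroman-4-one | COc1cc2OC(C)(C)CC(=O)c2c(OC)c1C | intermediate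
19 | 5,7-dihydroxy-2,2,6-trimethylchroman-4-one | Cc1c(O)cc2OC(C)(C)CC(=O)c2c1O | intermediate
20 | 8-[(dimethylamino)methyl]-5,7-dihydroxy-2,2,6-trimethylchroman-4-one | CN(C)Cc1c(O)c(C)c(O)c2C(=O)CC(C)(C)Oc12 | intermediate
21 | 5-hydroxy-2,2,6-trimethyl-8-methylidene-2,3-dihydro-4H-chromene-4,7(8H)-dione | C=C1C(=O)C(C)=C(O)C2=C1OC(C)(C)CC2=O | intermediate
22 | (2R)-1-{3-[(5,7-dihydroxy-2,2,6-trimethyl-4-oxochroman-8-yl)methyl]-2,6-dihydroxy-4-methoxy-5-methylphenyl}-2-methylbutan-1-one (CNP0303209.1) | CC[C@@H](C)C(=O)c1c(O)c(C)c(OC)c(Cc2c(O)c(C)c(O)c3c2OC(C)(C)CC3=O)c1O | target

## Step count and risks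

Total: 11 steps. Longest linear sequence: 6 steps (1 to 22 through steps 1, 2, 3, 5, 6 and 11). The chromanone branch has 5 steps (7 to 11), and the amide branch joins after one step.

**Step 6 (key step).**
- What may go wrong: the ring-opened ester is a vinylogous carbonate of low electrophilicity, so closure may be slow and 11 merely recovered. Methoxide may instead attack the side-chain ketone and split the chain by retro-Claisen cleavage. Slow epimerization on prolonged heating in base is the third concern.
- Fallback: ring A is made by acylation instead of folding. It sets out from 6, which oxalyl chloride converts into (2R)-2-methylbutanoyl chloride F1. F1 acylates commercial 2-methylphloroglucinol (Cc1c(O)cc(O)cc1O), whose two free carbons are equivalent, under AlCl3 to give (2R)-2-methyl-1-(2,4,6-trihydroxy-3-methylphenyl)butan-1-one F2. The only non-chelated hydroxyl of F2, para to the ketone, is methylated with one equivalent of Me3SiCHN2 or Me2SO4/K2CO3. The route is rejoined at 13.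

**Step 5.**
- What may go wrong: proton transfer may compete with addition. Anion 9 may deprotonate the alpha-position of 8, eroding enantiopurity, or may condense with the lactone carbonyl of a second molecule of 5.
- Fallback: acylation before O-methylation. It sets out from 4, which two equivalents of LiN(iPr)2 convert into its O,C-dianion, a more nucleophilic and less self-electrophilic carbanion. Acylation with 8 gives 4-hydroxy-3-methyl-6-[(3R)-3-methyl-2-oxopentyl]-2H-pyran-2-one F3. Its strongly acidic 4-hydroxyl is then methylated selectively with Me3SiCHN2. The route is rejoined at 11.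

**Step 9.**
- What may go wrong: Lewis-acid opening of ring C at the tertiary ether, followed by reclosure on the freed C5 oxygen, would move the methyl group to C8 in effect. Cleavage of the C7 ether, which is flanked by the methyl group, may also be incomplete.
- Fallback: no protecting groups, with separation in place of regiocontrol. It sets out from 17, which is condensed directly with commercial 2-methylphloroglucinol (Cc1c(O)cc(O)cc1O) in BF3·OEt2 or Eaton's reagent. The 6-methyl chromanone is separated chromatographically from its isomer 5,7-dihydroxy-2,2,8-trimethylchroman-4-one F4. The route is rejoined at 19.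

**Step 11.**
- What may go wrong: the attack of the hindered C5' carbon (between a methoxy and a chelated hydroxyl) may be slow. That would allow reversible O-alkylation, re-addition of the amine, and exchange of the bridge through quinone methides to give symmetrical dimers.
- Fallback: the roles of the two halves are exchanged. It sets out from 13, which is aminomethylated with bis(dimethylamino)methane to (2R)-1-{3-[(dimethylamino)methyl]-2,6-dihydroxy-4-methoxy-5-methylphenyl}-2-methylbutan-1-one F5. F5 is heated with 19, whose unhindered C8 now acts as the nucleophile towards the ring A quinone methide. The route is rejoined at 22.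

## Further compounds

F1 | step 6 | (2R)-2-methylbutanoyl chloride | CC[C@@H](C)C(Cl)=O
F2 | step 6 | (2R)-2-methyl-1-(2,4,6-trihydroxy-3-methylphenyl)butan-1-one | CC[C@@H](C)C(=O)c1c(O)cc(O)c(C)c1O
F3 | step 5 | 4-hydroxy-3-methyl-6-[(3R)-3-methyl-2-oxopentyl]-2H-pyran-2-one | CC[C@@H](C)C(=O)Cc1cc(O)c(C)c(=O)o1
F4 | step 9 | 5,7-dihydroxy-2,2,8-trimethylchroman-4-one | Cc1c(O)cc(O)c2C(=O)CC(C)(C)Oc12
F5 | step 11 | (2R)-1-{3-[(dimethylamino)methyl]-2,6-dihydroxy-4-methoxy-5-methylphenyl}-2-methylbutan-1-one | CC[C@@H](C)C(=O)c1c(O)c(C)c(OC)c(CN(C)C)c1O
A1 | alternative 1 | 5,7-bis(benzyloxy)-8-[(4-ethoxy-6-hydroxy-2-methoxy-3-methylphenyl)methyl]-2,2,6-trimethylchroman-4-one | CCOc1cc(O)c(Cc2c(OCc3ccccc3)c(C)c(OCc3ccccc3)c3C(=O)CC(C)(C)Oc23)c(OC)c1C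
A2 | alternative 1 | 3-ethoxy-2-methylcyclobut-2-en-1-one | CCOC1=C(C)C(=O)C1
A3 | alternative 1 | 5,7-bis(benzyloxy)-8-(3-methoxyprop-2-yn-1-yl)-2,2,6-trimethylchroman-4-one | COC#CCc1c(OCc2ccccc2)c(C)c(OCc2ccccc2)c2C(=O)CC(C)(C)Oc12
A4 | alternative 2 | 3-hydroxy-4-{[2-hydroxy-4,6-bis(methoxymethoxy)-5-methyl-3-(3-methylbut-2-enoyl)phenyl]methyl}-5-methoxy-6-methyl-2-[(2R)-2-methylbutanoyl]phenyl (2R)-2-methylbutanoate | CC[C@@H](C)C(=O)c1c(O)c(Cc2c(O)c(C(=O)C=C(C)C)c(OCOC)c(C)c2OCOC)c(OC)c(C)c1OC(=O)[C@H](C)CC
A5 | alternative 2 | 4-{[2,4-bis(methoxymethoxy)-3-methyl-6-[(3-methylbut-2-enoyl)oxy]phenyl]methyl}-5-methoxy-6-methyl-1,3-phenylene bis[(2R)-2-methylbutanoate] | CC[C@@H](C)C(=O)Oc1cc(OC(=O)[C@H](C)CC)c(C)c(OC)c1Cc1c(OC(=O)C=C(C)C)cc(OCOC)c(C)c1OCOC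
A6 | alternative 3 | 5-ethoxy-4-methyl-3-(triisopropylsilyloxy)-2-[(2,4,6-trimethoxy-3-methylphenyl)methyl]phenol | CCOc1cc(O)c(Cc2c(OC)cc(OC)c(C)c2OC)c(O[Si](C(C)C)(C(C)C)C(C)C)c1C
A7 | alternative 3 | 4-diazo-2-ethoxypent-1-en-3-one | CCOC(=C)C(=O)C(C)=[N+]=[N-]
A8 | alternative 3 | triisopropyl{[3-(2,4,6-trimethoxy-3-methylphenyl)prop-1-yn-1-yl]oxy}silane | COc1cc(OC)c(C)c(OC)c1CC#CO[Si](C(C)C)(C(C)C)C(C)C
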